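In a one-step world a flask has one time constant, and given long enough, all the starting material becomes target. These flasks fed two routes: the catalyst cycle makes target, while the protic impurity destroys starting material one for one, giving quenched substrate.

| setting | Tuesday's | Sunday's | ochre | amber |
|---|---|---|---|---|
| starting material | 0.20 M | 0.20 M | 0.20 M | 0.20 M |
| reagent | 0.35 M | 0.54 M | 0.400 M | 0.260 M |
| protic impurity | 0.10 M | 0.10 M | 0.100 M | 0.100 M |
| free catalyst | 1.9 mM | 1.9 mM | 1.9 mM | 1.9 mM |
| temperature | 55 °C | 66 °C | 70 °C | 50 °C |
| remark | run made earlier | run made earlier |  |  |
| time |  |  | 20 h | 20 h |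

| run | time / h | target / % |
|---|---|---|
| Tuesday's | 0.667 | 23 |
| Tuesday's | 2.00 | 53 |
| Tuesday's | 4.00 | 54 |
| Tuesday's | 5.00 | 53 |
| Tuesday's | 8.00 | 53 |
| Tuesday's | 10.0 | 52 |
| Sunday's | 0.667 | 53 |
| Sunday's | 1.33 | 55 |
| Sunday's | 2.50 | 54 |
| Sunday's | 4.00 | 53 |
| Sunday's | 5.00 | 54 |

(standard deviation of a reading: 1.5 percentage points)

1. the flask that ends with the higher amount of target, in percent of the starting material charged, or "neither" when 2 percentage points or less lies between them (ochre / amber / neither)
2. final target, as a percentage of the starting material charged, in ochre
3. final target, as a percentage of the starting material charged, in amber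

I turned the question round and asked what would have to be true for ochre and amber to end more than 2 percentage points apart. I called r the charge ratio, impurity over starting material, 0.500, the same in both flasks. Once the starting material has gone, target equals 1 − r plus r·u, where u is the share of the impurity charge left unspent, so the base is 50.0%. A gap beyond the margin therefore needed the two values of u to differ by 4 points.

The mean plateaus read 53.0% on Tuesday and 53.8% on Sunday, which as readings put u near 6.00% and 7.60%. These two values, which carry the scatter, lie 1.6 points apart between 55 °C and 66 °C, where reagent differed as well, and ochre and amber stand outside that temperature range. Reagent running short could also open a gap, but amber's reagent, 0.260 M, exceeded the 0.108 M that Sunday's plateau reading implies was consumed. Amber's 20 h was also ten times the 2.00 h by which Tuesday's run had flattened, though Tuesday's run was warmer and held more reagent. I committed to neither flask winning, with both above 50.0%.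

The forecast gave neither, with 53.5% for ochre and 53% for amber: “The yield is therefore set by stoichiometry, not conditions”. Ochre ended at 51.6% and amber at 51.9%, so the answer was neither.

    reagent + free catalyst ⇌ catalyst intermediate A (K = 1.70 L mol⁻¹, k = 1.80 L mol⁻¹ min⁻¹, Ea = 59.0 kJ mol⁻¹, ΔH = −32.0 kJ mol⁻¹)
    starting material + catalyst intermediate A → catalyst intermediate B (k = 150 L mol⁻¹ min⁻¹, Ea = 61.0 kJ mol⁻¹)
    catalyst intermediate B → free catalyst + target (k = 3.00 min⁻¹, Ea = 96.0 kJ mol⁻¹)
    starting material + protic impurity → quenched substrate (k = 0.280 L mol⁻¹ min⁻¹, Ea = 82.0 kJ mol⁻¹)
    (constants at 50 °C)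

Impurity left, as a share of its own charge, was 3.12% in ochre and 3.83% in amber, and r turns ochre's figure into 51.6% target. Amber's target moved by 5 points when its impurity charge alone went to 0.0883 M or 0.113 M. A neighbour of ochre charged with 0.080 M of starting material had r = 1.25 equiv, and starting material, the limiting reagent, stood at 0% after 20.0 h. With 54% of its impurity left, r gives 58.1% quenched, and its target stood at 41.9%.

The numbers in the tables were generated by integration for an exercise, and the scatter is random.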